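(The numbers in the tables were generated by integration with constants of no real substance; the scatter is artificial.)

Two lengths and one choice between them were asked of me, for the flasks south-west and east, and the earlier violet run was what I had to go on.

| flask | free monomer | transfer agent | initiator | impurity | remark | time |
|---|---|---|---|---|---|---|
| violet | 1 M (fed, over 1.0 h) | 0.10 M | 2.2 mol% | 2.6 mM | run made earlier; the fed solution adds 0.20 times the starting volume |  |
| south-west | 1.0 M (fed, over 1.0 h) | 0.100 M | 1.5 mol% | 2.6 mM | the fed solution adds 0.20 times the starting volume | 25 h |
| east | 3.0 M (fed, over 1.0 h) | 0.100 M | 1.5 mol% | 2.6 mM | the fed solution adds 0.20 times the starting volume | 25 h |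

violet run (percent of the free monomer charged)

| time / h | monomer in chains / % | free monomer / % |
|---|---|---|
| 0.417 | 0 | 39 |
| 0.833 | 0 | 81 |
| 1.33 | 3 | 100 |
| 2.50 | 7 | 90 |
| 5.00 | 20 | 77 |

(readings scatter by 2 percentage points)

- charges are per starting volume, the dose included; the dosed solution carries all of it
- the average divides the monomer in chains by the number of chains begun, living and dead together
- reactions considered so far: free monomer + living end -> monomer in chains + living end; living end + transfer agent -> dead chain; free monomer -> uncatalysed product; initiator + impurity -> spent initiator; free monomer + initiator -> living end + monomer in chains
- the earlier runs do not show the number of chains; that part of a forecast is a guess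
- percentages count the whole charge, also what has not yet gone in
- no earlier run changes the charge of initiator; that part of a forecast is a guess

1. which of the two ends with the longer chains by the average number of monomer units in a chain (chains begun, living or dead) ("neither" if they lie within 10%) (south-west / east / neither)
2. average number of monomer units in a chain (chains begun, living or dead) at the end, south-west
3. average number of monomer units in a chain (chains begun, living or dead) at the end, east

I followed one initiator molecule through its forks. At the first it meets impurity or free monomer, and I assumed that each impurity spends one initiator before growth matters, which violet cannot show. In south-west the initiator charged minus the impurity charged is 12.4 mM, and I called this difference the usable initiator, u; it is 42.4 mM in east and 19.4 mM in violet. I took each usable initiator to begin one chain, and a dead chain still counts as begun, so my length was L = Xc/u, where X is the share of the charge c that stands in chains.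

That was my first rung; the dosing, 1.0 h, came next. Growth came after it: violet's free monomer fell from 100% at 1.33 h to 77% at 5.00 h, a pseudo-first-order rate g of 0.0712 /h as read, so the time 1/g is 14.0 h, longer than the dosing. Below growth I put the uncatalysed loss, since violet's two columns still summed to 97.0% at 5.00 h, with each reading good to 2 percentage points, so the missing part was smaller than the monomer in chains.

I guessed that g scales with u, as no earlier run changes the initiator. Over the time after dosing, I put south-west at 0.0455 /h, giving X = 66.5% and L = 53.6. I put east at 0.156 /h, giving X = 97.6% and L = 69.1, so I reckoned east the longer.

The forecast chose east, with 45 (28 to 80) for south-west and 67 (50 to 110) for east. Its ground was “South-west then runs at about 0.03 /h: about 50 % conversion by 25 h”, and its south-west stood below my reckoning.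

The flasks gave 54.3 in south-west, with 65.9% in chains at 25.0 h, and 70.2 in east, so east ended longer.

    free monomer + living end → monomer in chains + living end, rate k1*[living end]*[free monomer] (k = 0.00219 /M/s)
    living end + transfer agent → dead chain (kL = 1.38 × 10⁻⁴ /M/s)
    free monomer → uncatalysed product (k = 4.77 × 10⁻⁷ /s)
    initiator + impurity → spent initiator (k = 1.11 /M/s)
    free monomer + initiator → living end + monomer in chains (k = 8.69 × 10⁻⁵ /M/s)

A neighbouring flask is south-west with 0.6 mol% of initiator. There u falls from 12.4 mM to 3.40 mM, the impurity charge being 43.3% of the initiator charge. The same reckoning gives a rate of 0.0125 /h, then X = 25.9% and L = 76.1. Simulated, this neighbour held 26.1% in chains at 25.0 h and reached an average of 77.0 monomer units in a chain.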